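The readings are simulated from invented constants.

A ratio of 2.87 is what the runs so far offer: Sunday's flask, at 5 °C, held 4.3% left-handed product against 1.5% right-handed product after 150 d, and that right-handed reading carries a scatter of 0.3 percentage points. This ratio of two amounts, made in the same time from a racemate, is the selectivity factor. Its zero is the symmetric case: mirror-image substrates that a catalyst does not tell apart give a ratio of one and equal shares of the two products. A single-handed catalyst shifts that by an energy, the handedness gap, which is the gas constant times the absolute temperature times ln of the ratio: 2.44 kJ mol⁻¹ as read from Sunday's run.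

common to all: free catalyst 1.5 mM; added ligand 1.2 mM
- Thursday's: left-handed substrate 23 mM; right-handed substrate 23 mM; reagent 92 mM; temperature −45 °C; run made earlier
- Sunday's: left-handed substrate 92 mM; right-handed substrate 92 mM; reagent 92 mM; temperature 5 °C; run made earlier
- Monday's: left-handed substrate 46 mM; right-handed substrate 46 mM; reagent 140 mM; temperature −45 °C; run made earlier
- west: left-handed substrate 46 mM; right-handed substrate 46 mM; reagent 92.0 mM; temperature 50 °C; time 25 d
- south-east: left-handed substrate 46 mM; right-handed substrate 46 mM; reagent 92.0 mM; temperature −40 °C; time 25 d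
- north-east: left-handed substrate 46 mM; right-handed substrate 46 mM; reagent 92.0 mM; temperature 20 °C; time 25 d
- north-west: left-handed substrate 46 mM; right-handed substrate 46 mM; reagent 92.0 mM; temperature −10 °C; time 25 d

| run | time / d | left-handed product / % | right-handed product / % |
|---|---|---|---|
| Thursday's | 150 | 0.2 | 0.1 |
| Thursday's | 400 | 0 | 0.1 |
| Thursday's | 800 | 0 | 0.2 |
| Thursday's | 1200 | 0 | 0 |
| Thursday's | 1500 | 0.6 | 0 |
| Sunday's | 12.0 | 0.7 | 0 |
| Sunday's | 25.0 | 0.3 | 0 |
| Sunday's | 40.0 | 1.1 | 0.6 |
| Sunday's | 80.0 | 2.5 | 0.8 |
| Sunday's | 150 | 4.3 | 1.5 |
| Monday's | 150 | 0.6 | 0 |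
| Monday's | 300 | 0 | 0 |
| Monday's | 400 | 0 | 0 |
| Monday's | 800 | 0 | 0 |
| Monday's | 1500 | 0.3 | 0 |

(each reading ± 0.3 percentage points)

- free catalyst is single-handed; left-handed substrate and right-handed substrate are mirror images of each other, charged as a racemate, each of them at the stated concentration

1. the flask that comes out highest in share of left-handed product in all that became left-handed product or right-handed product, or "all alike" when all lie within 1.5 percentage points (west / south-east / north-east / north-west / all alike)
2. share of left-handed product in all that became left-handed product or right-handed product, west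
3. share of left-handed product in all that became left-handed product or right-handed product, south-east
4. share of left-handed product in all that became left-handed product or right-handed product, north-east
5. share of left-handed product in all that became left-handed product or right-handed product, north-west

These two amounts carry the argument. The overall speed drops out of their ratio while the substrates stay near their charge, and at its last reading Sunday's flask had turned 5.80% of the two substrates together into product. The runs at −45 °C give no ratio, since their largest reading, 0.6%, is twice the scatter.

My reckoning holds the gap fixed and assumes neither substrate is drawn down. South-east, the coldest flask, then gets a ratio of 3.51 and a share of 77.8%, and so comes highest, while west gets 2.48 and 71.2%.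

The forecast names south-east, with 69% for west, which is lower than my figure, 78% for south-east, 73% for north-east and 75% for north-west, and warns: “The temperature trend is an extrapolation”.

The flasks give 85.0% in west, 94.6% in south-east, 83.2% in north-east and 82.9% in north-west, so the highest is south-east.

    free catalyst + left-handed substrate ⇌ catalyst intermediate A (K = 33.0 M⁻¹, k = 190 M⁻¹ h⁻¹, Ea = 46.0 kJ mol⁻¹, ΔH = −40.0 kJ mol⁻¹)
    free catalyst + right-handed substrate ⇌ catalyst intermediate B (K = 37.0 M⁻¹, k = 500 M⁻¹ h⁻¹, Ea = 51.0 kJ mol⁻¹, ΔH = −60.0 kJ mol⁻¹)
    reagent + catalyst intermediate A → free catalyst + left-handed product (k = 8.60 M⁻¹ h⁻¹, Ea = 74.0 kJ mol⁻¹)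
    reagent + catalyst intermediate B → free catalyst + right-handed product (k = 0.680 M⁻¹ h⁻¹, Ea = 78.0 kJ mol⁻¹)
    reagent ⇌ dormant form (K = 0.340, k = 0.0170 h⁻¹, Ea = 109 kJ mol⁻¹, ΔH = −13.0 kJ mol⁻¹)
    free catalyst + added ligand ⇌ idle complex, settled at all times (K = 10000 M⁻¹, ΔH = 17.0 kJ mol⁻¹)
    (constants at 50 °C)

South-east's share is a ratio of 17.4 and a gap of 5.53 kJ mol⁻¹, larger than Sunday's reading of 2.44 kJ mol⁻¹, while a repeat of south-east at −15 °C gives 87.3% and a gap of 4.14 kJ mol⁻¹. In south-east, free catalyst has a half-life of 1.9 d by the forward binding of right-handed substrate alone at 25.0 d, against 1500 d for catalyst intermediate A by its step with reagent at 12.5 d. At 25.0 d that flask's catalyst stands 43.2% as catalyst intermediate A and 56.6% as catalyst intermediate B, with left-handed product at 0.00723%.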